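**Retrosynthetic overview**
1. Target 5 ⇒ alkene 3: the C11–OH is put in last by Markovnikov, trans-diaxial hydration of the ring B alkene.
2. 3 ⇒ 2: ring B (C10–C15 bond, C14–Br) by enantioselective bromonium-initiated cyclisation of the homogeranyl chain, ended by proton loss.
3. 2 ⇒ 1: ring A (bromotetrahydropyran; C7–O bond and C6–Br, the key step) by catalyst-controlled 6-endo bromoetherification of racemic geranyllinalool; only the (S)-half of 1 is carried on.
4. Ring order: ring A first (it removes the C6=C7 alkene, so ring B stops at a monocycle), then ring B, then the hydroxyl.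

**Assumptions and conventions**
- Assumption: isomerically pure, racemic (6E,10E)-geranyllinalool is bought. Atom numbers C1–C16 are those of its hexadecane chain and are used for all compounds.
- Catalyst: 3,3′-(2,4,6-iPr3C6H2)2-BINOL N-triflyl thiophosphoramide, (ArO)2P(=S)NHSO2CF3, C51H57F3NO4PS2. The antipode needed is the one that passes Br+ to the Re face of the CH alkene carbon; the sense of induction is to be established in a model run.
- Stereochemical plan: C3 is not created but selected (diastereomer separation after step 1). C6/C7 and C14/C10 are catalyst-set. C11 is substrate-controlled in step 3.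

**Step 1**
Reactants: 1 racemic (6E,10E)-geranyllinalool [(6E,10E)-3,7,11,15-tetramethylhexadeca-1,6,10,14-tetraen-3-ol]
Product: 2 (2S,3R,6S)-3-bromo-2-[(3E)-4,8-dimethylnona-3,7-dien-1-yl]-2,6-dimethyl-6-vinyltetrahydro-2H-pyran
Conditions: NBS (1.05 equiv), 3,3′-(2,4,6-iPr3C6H2)2-BINOL N-triflyl thiophosphoramide (10 mol %, the enantiomer that gives the (2S,3R)-pyran), toluene/CH2Cl2 3:1, 4 Å MS, −78 °C; SiO2 chromatography
Reagents that add atoms: N-bromosuccinimide (NBS), O=C1CCC(=O)N1Br
Why: Proposed new method: the P=S sulfur takes Br+ from NBS while the N-triflyl amide site hydrogen-bonds the tertiary O–H, so Br+ is relayed to the nearest trisubstituted alkene (C6=C7) on its C6-Re face and the bound hydroxyl closes anti on the more substituted C7 (Markovnikov 6-endo bromoetherification of the E-alkene), which sets C6 (R) and C7 (S) under catalyst control in both enantiomers of 1; the (S)-half gives 2 and the (R)-half gives the (2S,3R,6R)-pyran, a diastereomer removed on silica (a stereodivergent reaction on a racemate); the closest known reactions are chiral Lewis-base/Brønsted-acid catalysed bromocycloetherifications of 5-arylpentenols and thiophosphoramide-catalysed bromo-polyene cyclisations, neither shown for a tertiary alkenol inside a triene.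

**Step 2**
Reactants: 2 (2S,3R,6S)-3-bromo-2-[(3E)-4,8-dimethylnona-3,7-dien-1-yl]-2,6-dimethyl-6-vinyltetrahydro-2H-pyran
Product: 3 (2S,3R,6S)-3-bromo-2-{2-[(1S,5R)-5-bromo-2,6,6-trimethylcyclohex-2-en-1-yl]ethyl}-2,6-dimethyl-6-vinyltetrahydro-2H-pyran
Conditions: NBS (1.1 equiv), 3,3′-(2,4,6-iPr3C6H2)2-BINOL N-triflyl thiophosphoramide (10 mol %, the enantiomer that delivers C14 R), toluene/CH2Cl2 3:1, −78 to −60 °C; AgNO3-impregnated SiO2 to remove minor alkene isomers
Reagents that add atoms: N-bromosuccinimide (NBS), O=C1CCC(=O)N1Br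
Why: Proposed new method: the same chiral P=S–Br+ carrier passes Br+ to the C14-Re face of the terminal alkene (the only bromiranium ion with a six-membered chair cyclisation open to it), the (E)-C10=C11 alkene attacks C15 anti to bromine through a chair with Br and the C9 chain both equatorial (sets C14 R and C10 cis to Br), and the C11 cation loses the axial H-12 to the succinimide anion (E1) to give the endocyclic alkene; the closest known reaction is the thiophosphoramide-catalysed enantioselective bromonium cyclisation of homogeranyl arenes, here ended by proton loss as in the achiral TBCO or Et2SBr·SbCl5Br cyclisations that give snyderol-type alkenes.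

**Step 3**
Reactants: 3 (2S,3R,6S)-3-bromo-2-{2-[(1S,5R)-5-bromo-2,6,6-trimethylcyclohex-2-en-1-yl]ethyl}-2,6-dimethyl-6-vinyltetrahydro-2H-pyran
Product: 5 (1S,2R,4R)-4-bromo-2-{2-[(2S,3R,6S)-3-bromo-2,6-dimethyl-6-vinyltetrahydro-2H-pyran-2-yl]ethyl}-1,3,3-trimethylcyclohexan-1-ol (target CNP0244533.1), via acetoxymercurio alcohol 4 (not isolated)
Conditions: Hg(OAc)2 (1.1 equiv), THF/H2O 1:1, 0 °C to rt; then 3 M NaOH, NaBH4, 0 °C
Reagents that add atoms: water, O; mercury diacetate Hg(OAc)2, CC(=O)O[Hg]OC(C)=O (its HgOAc group stays only in 4)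
Why: Oxymercuration–demercuration (Markovnikov hydration): divalent mercury takes the alkene face away from the axial C15 methyl, water opens the mercurinium ion anti at the tertiary C11 in the trans-diaxial (Fürst–Plattner) sense, which puts the OH axial and cis to the C9 chain (C11 S, the epimer that plain anti capture of the cyclisation cation by water would not give), and NaBH4 then replaces Hg by H at C12 without touching the C–Br bonds or the hindered, oxygen-deactivated vinyl group.

**Compound list**
1 | racemic (6E,10E)-3,7,11,15-tetramethylhexadeca-1,6,10,14-tetraen-3-ol (geranyllinalool) | C=CC(C)(O)CC/C=C(\C)CC/C=C(\C)CCC=C(C)C | starting material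
2 | (2S,3R,6S)-3-bromo-2-[(3E)-4,8-dimethylnona-3,7-dien-1-yl]-2,6-dimethyl-6-vinyltetrahydro-2H-pyran | C=C[C@]1(C)CC[C@@H](Br)[C@](C)(CC/C=C(\C)CCC=C(C)C)O1 | intermediate
3 | (2S,3R,6S)-3-bromo-2-{2-[(1S,5R)-5-bromo-2,6,6-trimethylcyclohex-2-en-1-yl]ethyl}-2,6-dimethyl-6-vinyltetrahydro-2H-pyran | C=C[C@]1(C)CC[C@@H](Br)[C@](C)(CC[C@@H]2C(C)(C)[C@H](Br)CC=C2C)O1 | intermediate
4 | (1R,2R,4R,6R)-6-(acetoxymercurio)-4-bromo-2-{2-[(2S,3R,6S)-3-bromo-2,6-dimethyl-6-vinyltetrahydro-2H-pyran-2-yl]ethyl}-1,3,3-trimethylcyclohexan-1-ol (acetoxymercurio alcohol) | C=C[C@]1(C)CC[C@@H](Br)[C@](C)(CC[C@@H]2C(C)(C)[C@H](Br)C[C@@H]([Hg]OC(C)=O)[C@]2(C)O)O1 | intermediate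
5 | (1S,2R,4R)-4-bromo-2-{2-[(2S,3R,6S)-3-bromo-2,6-dimethyl-6-vinyltetrahydro-2H-pyran-2-yl]ethyl}-1,3,3-trimethylcyclohexan-1-ol | C=C[C@]1(C)CC[C@@H](Br)[C@](C)(CC[C@@H]2C(C)(C)[C@H](Br)CC[C@]2(C)O)O1 | target

**Step count and risks**
Total steps: 3. Longest linear sequence: 3.

The mirror image of 5 can only arise if both catalyst-controlled events err, so the ee of 5 is amplified. The remaining stereo-impurities are diastereomers, removed from 5 by crystallisation or preparative HPLC.

The three steps most likely to fail:

First, the bromoetherification that makes 2 (proposed new step). The risks are Br+ going to the terminal alkene instead of C6=C7, 5-exo closure to a tetrahydrofuran, and weak facial control. The fallback uses known chemistry and sets out from 1. Racemic 1 is resolved by preparative chiral SFC to (S)-(6E,10E)-geranyllinalool F1. F1 is then cyclised with 2,4,4,6-tetrabromocyclohexa-2,5-dienone (TBCO) in MeNO2, the classical uncatalysed 6-endo bromoetherification of linalool-type alcohols. Without catalyst control this gives 2 and the (2R,3S,6S)-pyran diastereomer F2 in about equal amounts; both are enantiopure because F1 is, and they are separated on silica. The route is rejoined at 2.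

Second, the bromocarbocyclisation that makes 3 (also an unprecedented use of the catalyst). The risks are lower enantiocontrol without an anchoring hydroxyl, alkene-isomer mixtures, and capture of the C11 cation by the pyran oxygen. The fallback uses known chemistry and sets out from 2. Achiral Et2SBr·SbCl5Br in MeNO2 at −25 °C, a reagent established for proton-loss-terminated bromocyclisations, gives 3 together with the ring B diastereomer (2S,3R,6S)-3-bromo-2-{2-[(1R,5S)-5-bromo-2,6,6-trimethylcyclohex-2-en-1-yl]ethyl}-2,6-dimethyl-6-vinyltetrahydro-2H-pyran F3, about 1:1, because the remote pyran cannot steer the new ring. The two are separated by preparative HPLC and the route is rejoined at 3.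

Third, the hydration that makes 5. The risks are competing oxymercuration of the vinyl group and slow reaction of the hindered ring alkene. The fallback sets out from 3. N-iodosuccinimide in DME/H2O at 0 °C is far more selective for the electron-rich trisubstituted alkene and gives, by the same anti, trans-diaxial opening, the iodohydrin (1R,2R,4R,6R)-4-bromo-2-{2-[(2S,3R,6S)-3-bromo-2,6-dimethyl-6-vinyltetrahydro-2H-pyran-2-yl]ethyl}-6-iodo-1,3,3-trimethylcyclohexan-1-ol F4. Radical deiodination with Bu3SnH (1.05 equiv) and Et3B/air in toluene at −40 °C removes iodine in preference to the secondary bromides and comes back to the route at 5.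

**Further compounds**
F1 | step 1 | (S)-(6E,10E)-3,7,11,15-tetramethylhexadeca-1,6,10,14-tetraen-3-ol | C=C[C@@](C)(O)CC/C=C(\C)CC/C=C(\C)CCC=C(C)C
F2 | step 1 | (2R,3S,6S)-3-bromo-2-[(3E)-4,8-dimethylnona-3,7-dien-1-yl]-2,6-dimethyl-6-vinyltetrahydro-2H-pyran | C=C[C@]1(C)CC[C@H](Br)[C@@](C)(CC/C=C(\C)CCC=C(C)C)O1
F3 | step 2 | (2S,3R,6S)-3-bromo-2-{2-[(1R,5S)-5-bromo-2,6,6-trimethylcyclohex-2-en-1-yl]ethyl}-2,6-dimethyl-6-vinyltetrahydro-2H-pyran | C=C[C@]1(C)CC[C@@H](Br)[C@](C)(CC[C@H]2C(C)(C)[C@@H](Br)CC=C2C)O1
F4 | step 3 | (1R,2R,4R,6R)-4-bromo-2-{2-[(2S,3R,6S)-3-bromo-2,6-dimethyl-6-vinyltetrahydro-2H-pyran-2-yl]ethyl}-6-iodo-1,3,3-trimethylcyclohexan-1-ol | C=C[C@]1(C)CC[C@@H](Br)[C@](C)(CC[C@@H]2C(C)(C)[C@H](Br)C[C@@H](I)[C@]2(C)O)O1
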